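**Retrosynthetic overview**

- Feature: rings A and B are cis-fused (H-5 and CH3-20 on one face) between the quaternary carbons C4 and C10, with the C3 ketone next to C4. C3–C4 and ring B (C5–C10) are therefore folded back into a bicyclo[2.2.2]oct-5-en-2-one, in which a vinyl group on the carbinol carbon can reach C10 only on the face that gives the cis fusion.
- Key disconnection: anionic oxy-Cope shift (C1–C10 made, C3–C8 cut) of a 2-vinylbicyclo[2.2.2]oct-5-en-2-ol. The bicycle comes from an enantioselective Diels–Alder reaction of 1,3-dimethylcyclohexa-1,3-diene with acrolein, excision of the formyl carbon and two enolate alkylations that build C4.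
- Side chain: formaldehyde ene reaction at C9 (C9–C11, moving C8(CH3)=C9 to the C8=C17 methylene), then C11 aldehyde, vinyl group, and hydroboration/B-alkyl Suzuki coupling (C12–C13) with methyl (Z)-3-iodobut-2-enoate; saponification, PMB removal and acetylation finish the route.
- Ring order: ring B (the cyclohexadiene) first, then the temporary C3–C4 bridge (Diels–Alder), then ring A (oxy-Cope), the bridge bond C3–C8 being cut in that same step.

Key step: step 11

Remark on locants: compounds 5–18 carry bicyclo[2.2.2]octane numbers; labdane locants are used in the text from 19 on (bicycle C2, C3, C4, C5, C6, C1 become labdane C3, C4, C5, C10, C9, C8; the vinyl carbons become C2 and C1; C18 is the oxygenated carbon on C4, C19 the methyl on C4, C20 the methyl on C10, C17 the carbon on C8).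

Assumption: the (5S)-imidazolidinone is taken to induce the same facial sense with diene 3 as with cyclohexa-1,3-diene (2R endo adduct); if the adduct proved antipodal, the (5R) catalyst would be used.

**Step 1**
Reactants: 1 3-methylcyclohex-2-en-1-one
Product: 2 1,3-dimethylcyclohex-2-en-1-ol (racemic)
Conditions: MeLi, Et2O, −78 → 0 °C; aq. NH4Cl
Reagents that add atoms: methyllithium, [Li]C
Why: Organolithium 1,2-addition to the enone carbonyl should give the tertiary allylic alcohol, whose stereocentre is destroyed in step 2.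

**Step 2**
Reactants: 2 1,3-dimethylcyclohex-2-en-1-ol
Product: 3 1,3-dimethylcyclohexa-1,3-diene
Conditions: TsOH·H2O (1 mol%), pentane, reflux with water separation; NaHCO3 wash; distillation
Reagents that add atoms: none
Why: Acid-catalysed E1 dehydration under equilibrating conditions should favour the conjugated endocyclic diene; the minor exocyclic isomer is locked s-trans and cannot enter the cycloaddition of step 3.

**Step 3**
Reactants: 3 1,3-dimethylcyclohexa-1,3-diene; 4 acrolein
Product: 5 (1R,2R,4R)-1,5-dimethylbicyclo[2.2.2]oct-5-ene-2-carbaldehyde (endo: formyl syn to the C5=C6 bridge)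
Conditions: (5S)-5-benzyl-2,2,3-trimethylimidazolidin-4-one·HCl (10 mol%), MeCN/H2O 95:5, 0 °C → rt; SiO2 chromatography (endo isomer kept)
Reagents that add atoms: none
Why: Iminium-activated organocatalytic Diels–Alder reaction in which the formyl-bearing carbon should join the methylated diene terminus (ortho to the 1-methyl, para to the 3-methyl group) in the endo mode, while the benzyl group of the catalyst shields one face of the E-iminium ion so that C2 forms R and thereby fixes both bridgeheads (1R,4R); the exo adduct is removed because it would lead to the enantiomeric ketone in step 5.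

**Step 4**
Reactants: 5 endo aldehyde
Product: 6 4-{[(1R,4R)-1,5-dimethylbicyclo[2.2.2]oct-5-en-2-ylidene]methyl}morpholine (E/Z mixture; used crude)
Conditions: morpholine (1.5 equiv), TsOH·H2O (1 mol%), PhH, reflux, Dean–Stark; concentrate
Reagents that add atoms: morpholine, C1COCCN1
Why: Enamine formation from the α-branched aldehyde should proceed with azeotropic water removal and erases the C2 stereocentre, which is no longer needed.

**Step 5**
Reactants: 6 morpholine enamine
Product: 7 (1R,4R)-1,5-dimethylbicyclo[2.2.2]oct-5-en-2-one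
Conditions: O2 (1 atm), CuCl (10 mol%), MeCN, 0 °C → rt
Reagents that add atoms: dioxygen, O=O
Why: Copper-catalysed oxygenation of the electron-rich enamine C=C bond (oxidative enamine cleavage) should excise the formyl carbon as a formamide and leave the ketone, the isolated trisubstituted ring alkene being too electron-poor to compete.

**Step 6**
Reactants: 8 4-methoxybenzyl alcohol; 9 chloromethyl methyl sulfide
Product: 10 1-methoxy-4-{[(methylsulfanyl)methoxy]methyl}benzene
Conditions: NaH, NaI (cat.), DME, 0 °C → rt
Reagents that add atoms: none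
Why: Williamson etherification of the sodium alkoxide with the α-chloro sulfide should give the methylthiomethyl ether.

**Step 7**
Reactants: 10 methylthiomethyl ether
Product: 11 1-[(chloromethoxy)methyl]-4-methoxybenzene (PMB chloromethyl ether; used at once)
Conditions: SO2Cl2, CH2Cl2, −78 °C; volatiles removed
Reagents that add atoms: sulfuryl chloride, O=S(=O)(Cl)Cl
Why: Chlorinolysis of the O,S-acetal (S-chlorination, oxocarbenium formation, capture by chloride) should give the α-chloro ether with only volatile by-products.

**Step 8**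
Reactants: 7 bicyclic ketone; 11 PMB chloromethyl ether
Product: 13 (1R,4R)-3-{[(4-methoxybenzyl)oxy]methyl}-1,5-dimethylbicyclo[2.2.2]oct-5-en-2-one (C3 epimers), via lithium enolate 12 (not isolated)
Conditions: LiN(iPr)2, THF, −78 °C; then 11, −78 → −30 °C
Reagents that add atoms: none
Why: The ketone can enolise only toward C3 (C1 is a quaternary bridgehead) and C-alkylation of the lithium enolate with the reactive α-chloro ether should follow; the C3 configuration formed here is irrelevant because C3 is planarised again in step 9.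

**Step 9**
Reactants: 13 mono-alkylated ketone
Product: 15 (1R,3R,4S)-3-{[(4-methoxybenzyl)oxy]methyl}-1,3,5-trimethylbicyclo[2.2.2]oct-5-en-2-one (3-CH3 syn to the C5=C6 bridge), via lithium enolate 14 (not isolated)
Conditions: LiN(iPr)2, THF, −78 °C; MeI, DMPU, −78 → −20 °C
Reagents that add atoms: iodomethane, CI
Why: Enolate alkylation under steric approach control: methyl iodide should approach C3 over the C5=C6 bridge, which has no inward-pointing hydrogen, rather than past the C8 methylene, so that methyl ends syn to the alkene bridge and the PMB-oxymethyl group syn to the ethano bridge (C3 R); the cold lithium enolate should not expel the β-alkoxide.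

**Step 10**
Reactants: 15 quaternary ketone; 16 vinylmagnesium bromide
Product: 17 (1R,2R,3R,4S)-2-ethenyl-3-{[(4-methoxybenzyl)oxy]methyl}-1,3,5-trimethylbicyclo[2.2.2]oct-5-en-2-ol (vinyl syn to the C5=C6 bridge)
Conditions: CeCl3 (anhydrous), THF, −78 °C, 16; then 15, −78 → 0 °C; aq. NH4Cl
Reagents that add atoms: none
Why: Organocerium 1,2-addition to a hindered, non-enolisable ketone should deliver vinyl from the olefin-bridge face (the small C3 methyl lies there, while the PMB-oxymethyl group and the ethano hydrogens block the other face), setting C2 (R) with the vinyl group syn to the alkene bridge as the rearrangement requires.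

**Step 11**
Reactants: 17 2-vinylbicyclo[2.2.2]oct-5-en-2-ol
Product: 20 (1R,4aR,8aS)-1-{[(4-methoxybenzyl)oxy]methyl}-1,4a,6-trimethyl-3,4,4a,7,8,8a-hexahydronaphthalen-2(1H)-one (cis-fused 3-oxo-8-ene in labdane locants), via potassium alkoxide 18 (not isolated), via potassium enolate 19 (not isolated)
Conditions: KH, 18-crown-6, THF, 0 °C → rt (50 °C if slow); aq. NH4Cl
Reagents that add atoms: none
Why: Deprotonation gives the crown-separated potassium alkoxide, which weakens the adjacent C1–C2 bond of the bicycle (labdane C8–C3) and triggers a concerted [3,3]-sigmatropic shift of the 1,5-diene CH2=CH–C2–C1–C6=C5 held in a boat by the bridged frame; the closest known reaction type is the anionic oxy-Cope rearrangement of 2-vinylbicyclo[2.2.2]oct-5-en-2-ols to cis-fused octalones. Ring A (six-membered carbocycle) is closed by the new bond between the vinyl terminus (labdane C1) and the methyl-bearing alkene carbon (labdane C10) in a sigmatropic mode, suprafacial on both allyl halves, through a six-membered boat transition state, while ring B is the cyclohexene of the bicycle released when C1–C2 breaks. The only new stereocentre, quaternary C10, is controlled by the bridged geometry: the vinyl terminus can bond only to the face of the C5=C6 bridge that looks at the carbinol bridge, so CH3-20 ends on the face of H-5 (cis fusion), and C4 and C5 are carried over unchanged. The step needs the [3,3] shift to win over a [1,3] shift or fragmentation and needs the vinyl group syn to the alkene bridge; the first should be secured by the enforced boat overlap and the irreversible formation of the C3 enolate, the second by the facial selectivity of step 10. The enolate forms only toward C2 (C4 is quaternary, so the PMB ether cannot be eliminated) and is protonated on work-up to the C3 ketone.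

**Step 12**
Reactants: 20 cis-fused octalone
Product: 21 (1R,4aS,5S,8aS)-5-(hydroxymethyl)-1-{[(4-methoxybenzyl)oxy]methyl}-1,4a-dimethyl-6-methylideneoctahydronaphthalen-2(1H)-one (C11 alcohol with C8=C17 methylene)
Conditions: (CH2O)n (2–3 equiv), Me2AlCl (3 equiv), CH2Cl2, −78 → 0 °C; cold 1 M HCl
Reagents that add atoms: formaldehyde (from paraformaldehyde), C=O
Why: Lewis-acid-promoted carbonyl-ene reaction in which formaldehyde should bond to the less substituted alkene carbon C9 and take hydrogen from the C17 methyl to give the exocyclic alkene, approaching on the convex face of ring B that carries H-5 and CH3-20 (ring A with the C4 substituents hangs under the other face), which sets C9 (S) with C11 cis to CH3-20; excess aluminium reagent is used because the ketone and ether oxygens also bind it.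

**Step 13**
Reactants: 21 homoallylic alcohol
Product: 22 (1S,4aS,5R,8aS)-5-{[(4-methoxybenzyl)oxy]methyl}-5,8a-dimethyl-2-methylidene-6-oxodecahydronaphthalene-1-carbaldehyde (C11 aldehyde; used crude)
Conditions: Dess–Martin periodinane, NaHCO3, CH2Cl2, 0 °C → rt
Reagents that add atoms: none
Why: Buffered Dess–Martin oxidation should give the β,γ-unsaturated aldehyde without epimerising C9 or moving the alkene into conjugation.

**Step 14**
Reactants: 22 C11 aldehyde
Product: 23 (1R,4aS,5S,8aS)-5-ethenyl-1-{[(4-methoxybenzyl)oxy]methyl}-1,4a-dimethyl-6-methylideneoctahydronaphthalen-2(1H)-one (C9 vinyl compound)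
Conditions: Ph3PCH3Br (1.3 equiv), KN(SiMe3)2 (1.2 equiv), THF, 0 °C; then 22, −78 → 0 °C
Reagents that add atoms: methyltriphenylphosphonium bromide, C[P+](c1ccccc1)(c1ccccc1)c1ccccc1.[Br-]
Why: Wittig methylenation should take the aldehyde far faster than the C3 ketone flanked by quaternary C4, and the cold, near-stoichiometric ylide should leave C9 unepimerised.

**Step 15**
Reactants: 24 methyl but-2-ynoate
Product: 25 methyl (Z)-3-iodobut-2-enoate
Conditions: NaI, AcOH, 115 °C
Reagents that add atoms: sodium iodide, [Na+].[I-]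
Why: Hydroiodination of the ynoate (conjugate addition of iodide, then protonation anti to it) should give the Z-β-iodoenoate selectively.

**Step 16**
Reactants: 23 C9 vinyl compound; 25 methyl (Z)-3-iodobut-2-enoate
Product: 27 methyl (2Z)-5-[(1S,4aS,5R,8aR)-5-{[(4-methoxybenzyl)oxy]methyl}-5,8a-dimethyl-2-methylidene-6-oxodecahydronaphthalen-1-yl]-3-methylpent-2-enoate, via alkylborane 26 (not isolated)
Conditions: (Sia)2BH [bis(3-methylbutan-2-yl)borane, from BH3·THF and 2-methylbut-2-ene, 0 °C], THF, 0 °C → rt; then 25, PdCl2(dppf) (dppf = 1,1'-bis(diphenylphosphino)ferrocene; 5 mol%), K3PO4 (aq.), DMF, 50 °C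
Reagents that add atoms: none
Why: Disiamylborane should hydroborate the monosubstituted vinyl group anti-Markovnikov much faster than the 1,1-disubstituted C8=C17 methylene (which 9-BBN would discriminate poorly) or the hindered C3 ketone, and the primary alkyl group is then transferred in a B-alkyl Suzuki–Miyaura coupling that retains the geometry of the iodoenoate and so gives the 13Z alkene.

**Step 17**
Reactants: 27 methyl ester
Product: 28 (2Z)-5-[(1S,4aS,5R,8aR)-5-{[(4-methoxybenzyl)oxy]methyl}-5,8a-dimethyl-2-methylidene-6-oxodecahydronaphthalen-1-yl]-3-methylpent-2-enoic acid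
Conditions: LiOH, THF/MeOH/H2O, rt → 40 °C; 1 M HCl to pH 3
Reagents that add atoms: lithium hydroxide, [Li+].[OH-]
Why: Saponification is done while the PMB ether is still in place, so that no β-hydroxy ketone is exposed to base (no retro-aldol loss of formaldehyde), and it should not disturb the Z alkene.

**Step 18**
Reactants: 28 PMB ether acid
Product: 29 (2Z)-5-[(1S,4aS,5R,8aR)-5-(hydroxymethyl)-5,8a-dimethyl-2-methylidene-6-oxodecahydronaphthalen-1-yl]-3-methylpent-2-enoic acid
Conditions: DDQ, CH2Cl2/pH 7 buffer, 0 °C → rt
Reagents that add atoms: none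
Why: Oxidative PMB cleavage (oxidation of the electron-rich benzyl ether, hydrolysis of the oxocarbenium ion) should leave the isolated alkenes, the enoic acid and the ketone untouched.

**Step 19**
Reactants: 29 hydroxy acid
Product: 30 (2Z)-5-[(1S,4aS,5R,8aR)-5-(acetoxymethyl)-5,8a-dimethyl-2-methylidene-6-oxodecahydronaphthalen-1-yl]-3-methylpent-2-enoic acid (target CNP0243698.1)
Conditions: Ac2O, pyridine, DMAP (cat.), CH2Cl2, 0 °C → rt; then aq. NaHCO3/THF; acidify to pH 3
Reagents that add atoms: acetic anhydride, CC(=O)OC(C)=O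
Why: DMAP-catalysed acetylation of the primary neopentyl alcohol should be clean, any mixed anhydride at the carboxylic acid being hydrolysed in the bicarbonate work-up, and no stereocentre is touched.

**Compound list**

1 | 3-methylcyclohex-2-en-1-one | CC1=CC(=O)CCC1 | starting material
2 | 1,3-dimethylcyclohex-2-en-1-ol (racemic) | CC1=CC(C)(O)CCC1 | intermediate
3 | 1,3-dimethylcyclohexa-1,3-diene | CC1=CC(C)=CCC1 | intermediate
4 | acrolein | C=CC=O | starting material
5 | (1R,2R,4R)-1,5-dimethylbicyclo[2.2.2]oct-5-ene-2-carbaldehyde (endo) | C1=C(C)[C@@H]2CC[C@@]1(C)[C@H](C=O)C2 | intermediate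
6 | 4-{[(1R,4R)-1,5-dimethylbicyclo[2.2.2]oct-5-en-2-ylidene]methyl}morpholine | C1=C(C)[C@@H]2CC[C@@]1(C)C(=CN3CCOCC3)C2 | intermediate
7 | (1R,4R)-1,5-dimethylbicyclo[2.2.2]oct-5-en-2-one | C1=C(C)[C@@H]2CC[C@@]1(C)C(=O)C2 | intermediate
8 | 4-methoxybenzyl alcohol | COc1ccc(CO)cc1 | starting material
9 | chloromethyl methyl sulfide | CSCCl | starting material
10 | 1-methoxy-4-{[(methylsulfanyl)methoxy]methyl}benzene | COc1ccc(COCSC)cc1 | intermediate
11 | 1-[(chloromethoxy)methyl]-4-methoxybenzene | COc1ccc(COCCl)cc1 | intermediate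
12 | lithium enolate of 7 (C2–O–Li, C2=C3) | C1=C(C)[C@@H]2CC[C@@]1(C)C(O[Li])=C2 | intermediate
13 | (1R,4R)-3-{[(4-methoxybenzyl)oxy]methyl}-1,5-dimethylbicyclo[2.2.2]oct-5-en-2-one (C3 epimers) | C1=C(C)[C@@H]2CC[C@@]1(C)C(=O)C2COCc3ccc(OC)cc3 | intermediate
14 | lithium enolate of 13 | C1=C(C)[C@@H]2CC[C@@]1(C)C(O[Li])=C2COCc3ccc(OC)cc3 | intermediate
15 | (1R,3R,4S)-3-{[(4-methoxybenzyl)oxy]methyl}-1,3,5-trimethylbicyclo[2.2.2]oct-5-en-2-one | C1=C(C)[C@@H]2CC[C@@]1(C)C(=O)[C@@]2(C)COCc3ccc(OC)cc3 | intermediate
16 | vinylmagnesium bromide | C=C[Mg]Br | starting material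
17 | (1R,2R,3R,4S)-2-ethenyl-3-{[(4-methoxybenzyl)oxy]methyl}-1,3,5-trimethylbicyclo[2.2.2]oct-5-en-2-ol | C1=C(C)[C@@H]2CC[C@@]1(C)[C@](O)(C=C)[C@@]2(C)COCc3ccc(OC)cc3 | intermediate
18 | potassium alkoxide of 17 | C1=C(C)[C@@H]2CC[C@@]1(C)[C@]([O-])(C=C)[C@@]2(C)COCc3ccc(OC)cc3.[K+] | intermediate
19 | potassium enolate of 20 (C2=C3 enolate) | C1=C(C)CC[C@H]2[C@]1(C)CC=C([O-])[C@@]2(C)COCc3ccc(OC)cc3.[K+] | intermediate
20 | (1R,4aR,8aS)-1-{[(4-methoxybenzyl)oxy]methyl}-1,4a,6-trimethyl-3,4,4a,7,8,8a-hexahydronaphthalen-2(1H)-one | C1=C(C)CC[C@H]2[C@]1(C)CCC(=O)[C@@]2(C)COCc3ccc(OC)cc3 | intermediate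
21 | (1R,4aS,5S,8aS)-5-(hydroxymethyl)-1-{[(4-methoxybenzyl)oxy]methyl}-1,4a-dimethyl-6-methylideneoctahydronaphthalen-2(1H)-one | C=C1CC[C@H]2[C@](C)(CCC(=O)[C@@]2(C)COCc3ccc(OC)cc3)[C@H]1CO | intermediate
22 | (1S,4aS,5R,8aS)-5-{[(4-methoxybenzyl)oxy]methyl}-5,8a-dimethyl-2-methylidene-6-oxodecahydronaphthalene-1-carbaldehyde | C=C1CC[C@H]2[C@](C)(CCC(=O)[C@@]2(C)COCc3ccc(OC)cc3)[C@H]1C=O | intermediate
23 | (1R,4aS,5S,8aS)-5-ethenyl-1-{[(4-methoxybenzyl)oxy]methyl}-1,4a-dimethyl-6-methylideneoctahydronaphthalen-2(1H)-one | C=C1CC[C@H]2[C@](C)(CCC(=O)[C@@]2(C)COCc3ccc(OC)cc3)[C@H]1C=C | intermediate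
24 | methyl but-2-ynoate | CC#CC(=O)OC | starting material
25 | methyl (Z)-3-iodobut-2-enoate | C/C(I)=C/C(=O)OC | intermediate
26 | B-alkyl disiamylborane from 23 (boron on C12) | C=C1CC[C@H]2[C@](C)(CCC(=O)[C@@]2(C)COCc3ccc(OC)cc3)[C@H]1CCB(C(C)C(C)C)C(C)C(C)C | intermediate
27 | methyl (2Z)-5-[(1S,4aS,5R,8aR)-5-{[(4-methoxybenzyl)oxy]methyl}-5,8a-dimethyl-2-methylidene-6-oxodecahydronaphthalen-1-yl]-3-methylpent-2-enoate | C=C1CC[C@H]2[C@](C)(CCC(=O)[C@@]2(C)COCc3ccc(OC)cc3)[C@H]1CC/C(C)=C\C(=O)OC | intermediate
28 | (2Z)-5-[(1S,4aS,5R,8aR)-5-{[(4-methoxybenzyl)oxy]methyl}-5,8a-dimethyl-2-methylidene-6-oxodecahydronaphthalen-1-yl]-3-methylpent-2-enoic acid | C=C1CC[C@H]2[C@](C)(CCC(=O)[C@@]2(C)COCc3ccc(OC)cc3)[C@H]1CC/C(C)=C\C(=O)O | intermediate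
29 | (2Z)-5-[(1S,4aS,5R,8aR)-5-(hydroxymethyl)-5,8a-dimethyl-2-methylidene-6-oxodecahydronaphthalen-1-yl]-3-methylpent-2-enoic acid | C=C1CC[C@H]2[C@](C)(CCC(=O)[C@@]2(C)CO)[C@H]1CC/C(C)=C\C(=O)O | intermediate
30 | (2Z)-5-[(1S,4aS,5R,8aR)-5-(acetoxymethyl)-5,8a-dimethyl-2-methylidene-6-oxodecahydronaphthalen-1-yl]-3-methylpent-2-enoic acid | C=C1CC[C@H]2[C@](C)(CCC(=O)[C@@]2(C)COC(C)=O)[C@H]1CC/C(C)=C\C(=O)O | target

**Step count**

Total step count: 19.
Longest linear sequence: 16 steps (steps 1–5, 8–14 and 16–19, from compound 1); steps 6–7 and step 15 are side branches.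

**Steps most likely to fail**

1. Step 12 (formaldehyde ene reaction). The aluminium reagent may be tied up by the ketone and ether oxygens or may cleave the PMB ether. Hydrogen may be taken from C7 instead of C17, giving the endocyclic alkene. The new methylene group may add a second formaldehyde. Fallback: setting out from 20, a thermal ene reaction with ethyl glyoxylate (toluene, sealed tube, about 140 °C, no aluminium reagent; Sc(OTf)3 catalysis as an option) should give the α-hydroxy ester F3 as C11 epimers. Saponification (LiOH, THF/H2O) should give the α-hydroxy acid F4, and oxidative decarboxylation with Pb(OAc)4 (PhH, rt) should give the aldehyde. The route is rejoined at 22.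

2. Step 16 (hydroboration and B-alkyl Suzuki coupling). The dialkylborane may also attack the C8=C17 methylene or slowly reduce the C3 ketone, and the hindered trialkylborane may transmetalate sluggishly. A C3 carbinol formed by over-reduction could be re-oxidised after coupling with Dess–Martin periodinane, since 27 carries no other hydroxyl group. Fallback: setting out from 23, RhCl(PPh3)3-catalysed hydroboration with pinacolborane (CH2Cl2, rt), which prefers monosubstituted alkenes and spares ketones, should give the isolable pinacol boronate F5. KHF2 (MeOH/H2O) should convert it into the potassium trifluoroborate F6, which is coupled with 25 (PdCl2(dppf), Cs2CO3, toluene/H2O, 80 °C). The route is rejoined at 27.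

3. Step 3 (organocatalytic Diels–Alder reaction). Bond formation at the methyl-bearing diene terminus may be slow, the acidic catalyst salt may isomerise or oligomerise the diene, and endo or enantioselectivity may erode. Fallback: setting out from 3, a Diels–Alder reaction with 2,2,2-trifluoroethyl acrylate is run under the oxazaborolidinium triflimide made from α,α-diphenylprolinol, o-tolylboroxine and HNTf2 (CH2Cl2, −78 → −20 °C), using the enantiomer of the catalyst that delivers the 2R adduct. This should give 2,2,2-trifluoroethyl (1R,2R,4R)-1,5-dimethylbicyclo[2.2.2]oct-5-ene-2-carboxylate F1. LiAlH4 (Et2O, 0 °C) should give [(1R,2R,4R)-1,5-dimethylbicyclo[2.2.2]oct-5-en-2-yl]methanol F2, and Swern oxidation gives the aldehyde. The route is rejoined at 5.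

**Further compounds**

F1 | step 3 | 2,2,2-trifluoroethyl (1R,2R,4R)-1,5-dimethylbicyclo[2.2.2]oct-5-ene-2-carboxylate | C1=C(C)[C@@H]2CC[C@@]1(C)[C@H](C(=O)OCC(F)(F)F)C2
F2 | step 3 | [(1R,2R,4R)-1,5-dimethylbicyclo[2.2.2]oct-5-en-2-yl]methanol | C1=C(C)[C@@H]2CC[C@@]1(C)[C@H](CO)C2
F3 | step 12 | α-hydroxy ester (ethyl glyoxylate ene adduct of 20: C9–CH(OH)CO2Et, C8=C17 methylene, C11 epimers) | C=C1CC[C@H]2[C@](C)(CCC(=O)[C@@]2(C)COCc3ccc(OC)cc3)[C@H]1C(O)C(=O)OCC
F4 | step 12 | α-hydroxy acid (C9–CH(OH)CO2H, C11 epimers) | C=C1CC[C@H]2[C@](C)(CCC(=O)[C@@]2(C)COCc3ccc(OC)cc3)[C@H]1C(O)C(=O)O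
F5 | step 16 | pinacol boronate (C12–Bpin from 23) | C=C1CC[C@H]2[C@](C)(CCC(=O)[C@@]2(C)COCc3ccc(OC)cc3)[C@H]1CCB1OC(C)(C)C(C)(C)O1
F6 | step 16 | potassium trifluoroborate (C12–BF3K) | C=C1CC[C@H]2[C@](C)(CCC(=O)[C@@]2(C)COCc3ccc(OC)cc3)[C@H]1CC[B-](F)(F)F.[K+]
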